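## The problem

Siphulin (23) is an achiral 2-benzylchromone: a γ-pyranone (ring B) fused to a resorcinol-type ring A and joined through one methylene at C2 to an orsellinic-acid-type ring C. There are no stereocentres, so the difficulties are regiochemistry and functional-group tolerance. Ring A carries the C8a oxygen, the C4a acyl carbon and the C5 heptyl chain on three adjacent carbons, with the C7 hydroxyl para to the acyl group. Acylating 5-heptylresorcinol at the carbon flanked by the chain would be hindered and would compete with the carbon between the two oxygens. Ring C is a 2,4-dihydroxy-6-alkylbenzoic acid, which loses CO2 readily in acid or on heating, so the free acid should appear only in the last step and under neutral conditions. The C2–C3–C4 chain is a masked 1,3-diketone whose C2 carbonyl lies next to the ring C ester; unmasked, such 2-(2-oxoalkyl)benzoates close to isocoumarins or naphthols, and the chromone itself opens in hydroxide. The enabling feature is that ring A (C4a acyl, C5 heptyl, C6 H, C7 OH, C8 H, C8a O) is a 2-acyl-3-alkylresorcinol: C4a and C5 map onto the two sp carbons of a heptyl alkynyl ketone, and C6–C7(O)–C8–C8a(O) onto an acetoacetate-derived 1,1,3-trioxygenated butadiene.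

## Retrosynthesis

**23 to 22.** The three O–benzyl bonds are cut last. Methyl ethers and a methyl ester would need boron halides and hydroxide, which the ring C acid and the pyranone do not tolerate. Benzyl groups fall together under neutral hydrogenolysis. The forward step must leave the C2=C3 bond of chromone 22 untouched.

**22 to 20.** The O1–C2 bond is cut, opening ring B to aryl ketone 20, in which C2 is a methyl enol ether. Cutting C4–C4a instead (ring acylation) would bring back the ring A regiochemistry problem. In 20 only the C8a hydroxyl can reach C2, so the forward addition–elimination has one outcome.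

**20 to 13 and 17.** The C5–C6 and C4a–C8a bonds are cut together, which removes ring A altogether. The precursors are the acyclic ynone 13 and the bis-silyloxy ketene acetal diene 17. Against acylation or Fries chemistry on a preformed heptylresorcinol, this cut places the acyl and heptyl groups ortho by construction, because they are the two ends of one alkyne. The forward Diels–Alder reaction must be regioselective, must choose the alkyne over the enone alkene, and must aromatise with retention of the C8a oxygen as a phenol. The methyl enol ether at C2 is essential: a free 1,3-diketone would add its enol oxygen to the ynone and close a pyranone before any cycloaddition.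

**13 to 9 and 10.** The C4–C(sp) bond is cut to N-methoxy-N-methylamide 9 and non-1-yne 10. Adding an acetylide to an aldehyde and oxidising would cost a step. The forward addition must stop at the ketone and ignore the hindered benzyl ester.

**9 to 7 to 4.** The enol ether C–O bond and then the C2–C3 bond are cut. β-Keto amide 7 comes from arylacetic acid 4 by two-carbon homologation through acyl Meldrum's acid 5 and acylketene 6, with the amide installed in the same operation. This avoids an ester-to-amide interchange on a base-sensitive intermediate. Enol ether formation under acid with an orthoformate (via ketal 8) is asked to give the conjugated, push–pull isomer.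

**4 to 2 to 1.** The benzylic C–CO2H bond is cut to the benzylic lithium species 3 of tribenzyl orsellinate 2, and the benzyl groups are cut to orsellinic acid 1, which already contains ring C with its full oxygenation pattern.

**17 to 15 to 14.** The diene comes from methyl acetoacetate 14 by two successive silylations, through silyl enol ether 15 and dienolate 16.

## Roads not taken

**Alternative 1:** The cut is through ring C at C1'–C6' and C4'–C5'. A 2-pyranone already carrying the chromone, benzyl 4-benzyloxy-6-(chromonylmethyl)-2-oxo-2H-pyran-5-carboxylate (A2), would be heated with 1,1-bis(trimethylsilyloxy)ethene (A3). The bridged lactone adduct would lose CO2 and silanol to give the tribenzyl compound A1 with the C5' phenol free.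
- Merits: the regiochemistry of the new arene is defined, and the endgame after A1 is a single hydrogenolysis, as short as in the chosen plan.
- Weak points: it builds the ring that can be bought (ring C is orsellinic acid) and leaves the hard ring A pattern to be made by other means. The 4-benzyloxy group makes A2 a less electron-poor pyranone, so forcing temperatures are likely. The chromone C2=C3 bond in A2 is a second acceptor for the ketene acetal A3.
- Comparison: A2 is no easier to reach than 13, so nothing is saved. The chosen plan spends its key step on the ring that actually needs it.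

**Alternative 2:** The cut is at C4–C4a. The (Z)-3-aryloxybut-2-enoic acid A5 would be activated (oxalyl chloride then SnCl4, or trifluoroacetic anhydride) and its acylium carbon would attack ring A ortho to the ether oxygen, closing the pyranone to A4 (C7 benzyl ether, C5' pivalate, ring C acetonide).
- Merits: this is a classical chromone closure, and the aryl vinyl ether is assembled convergently.
- Weak points: both carbons ortho to the ether oxygen are activated. The wanted one is flanked by the heptyl chain, and the other lies between two oxygens and leads to the 7-heptyl-5-benzyloxy isomer. The acid must have the Z geometry. Strong Lewis acid meets a benzyl ether, an acetonide and a vinylogous carbonate. Three kinds of protecting group lengthen the endgame, and opening the acetonide needs the hydroxide that the chromone resists poorly.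
- Comparison: step count is similar at best. The chosen plan has no regiochemical choice on ring A and removes all protection in one neutral step.

**Alternative 3:** The cut is at C3–C4 and O1–C2. Under [Cp*RhCl2]2 and AgSbF6 (a trivalent rhodium catalyst), the formyl C–H bond of salicylaldehyde A7 would be metalated and coupled with the carbene from sulfoxonium ylide A8. The phenol would then condense with the new ketone to give tetrabenzyl siphulin A6.
- Merits: this is the most convergent road. A8 is one acylation step from acid 4, and A7 is two steps (formylation, selective 4-O-benzylation) from 5-heptylresorcinol A9. If the key step worked here, the synthesis would be about three steps shorter than the chosen one.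
- Weak points: the acyl–rhodium intermediate sits next to the heptyl chain. The carbene insertion releases the free 1,3-diketone beside the ring C ester, hot and in the presence of a Lewis-acidic silver salt, which are the conditions for isocoumarin or naphthol formation. Ylides from enolisable benzyl ketones are a less proven class than aryl ones. Formylation of A9 is expected to favour the carbon next to the chain, so that point is minor.
- Comparison: the chosen plan concedes the step count. In return it offers a metal-free thermal key step whose regiochemistry is fixed by the alkyne, and it keeps the C2 carbonyl masked as an enol ether through every stage at which the ring C ester could be attacked.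

Key step: step 8

Remark on the chemistry: 1, 10 and 14 are taken as purchased; the double-bond geometries drawn for 15, 16 and 17 and the racemic carbons of 12, 18 and 21 have no consequence, because these atoms end as aromatic or trigonal carbons of the achiral target.

## Route

Step 1
Reactants: 1 orsellinic acid (2,4-dihydroxy-6-methylbenzoic acid)
Product: 2 benzyl 2,4-bis(benzyloxy)-6-methylbenzoate
Conditions: BnBr, K2CO3, DMF, 25 → 60 °C
Reagents that add atoms: benzyl bromide, BrCc1ccccc1
Why: Carboxylate O-alkylation followed by Williamson etherification of both phenols; the carboxylate is esterified at room temperature before warming, so the acid cannot decarboxylate.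

Step 2
Reactants: 2 benzyl 2,4-bis(benzyloxy)-6-methylbenzoate
Product: 4 2-[3,5-bis(benzyloxy)-2-(benzyloxycarbonyl)phenyl]acetic acid, via benzylic lithium species 3 (not isolated)
Conditions: LiN(i-Pr)2 (LDA), THF, −78 °C; CO2 (g), −78 → 0 °C; aq. HCl
Reagents that add atoms: carbon dioxide, O=C=O
Why: Lateral lithiation of an ortho-toluate (the methyl group is acidified by the ortho ester) and carboxylation of the benzylic anion; the 2,6-disubstituted ester is too hindered for self-condensation at −78 °C, and the amide base does not touch the benzyl ethers.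

Step 3
Reactants: 4 2-[3,5-bis(benzyloxy)-2-(benzyloxycarbonyl)phenyl]acetic acid
Product: 7 benzyl 2,4-bis(benzyloxy)-6-{4-[methoxy(methyl)amino]-2,4-dioxobutyl}benzoate, via acyl Meldrum's acid 5 (not isolated), via acylketene 6 (not isolated)
Conditions: Meldrum's acid, EDC·HCl, DMAP, CH2Cl2, 0 → 25 °C; then MeNHOMe·HCl, pyridine, toluene, 80 °C
Reagents that add atoms: Meldrum's acid (2,2-dimethyl-1,3-dioxane-4,6-dione), CC1(C)OC(=O)CC(=O)O1; N,O-dimethylhydroxylamine hydrochloride, CNOC.Cl
Why: Carbodiimide C-acylation of Meldrum's acid, then thermal loss of acetone and CO2 to acylketene 6, which the amine traps to give the β-keto N-methoxy-N-methylamide; this is the standard two-carbon homologation of a carboxylic acid to a β-keto amide.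

Step 4
Reactants: 7 benzyl 2,4-bis(benzyloxy)-6-{4-[methoxy(methyl)amino]-2,4-dioxobutyl}benzoate
Product: 9 benzyl 2,4-bis(benzyloxy)-6-{(E)-2-methoxy-4-[methoxy(methyl)amino]-4-oxobut-2-enyl}benzoate, via dimethyl ketal 8 (not isolated)
Conditions: HC(OMe)3, MeOH, H2SO4 (cat.), 25 → 50 °C
Reagents that add atoms: trimethyl orthoformate, COC(OC)OC; methanol, CO
Why: Acid-catalysed ketalisation with an orthoformate and loss of methanol towards the amide, the usual route from a β-keto carbonyl compound to its (E)-β-methoxy enoate-type ether; equilibration gives the conjugated push–pull isomer with methoxy trans to the carbonyl, and the hindered benzyl ester does not transesterify.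

Step 5
Reactants: 9 benzyl 2,4-bis(benzyloxy)-6-{(E)-2-methoxy-4-[methoxy(methyl)amino]-4-oxobut-2-enyl}benzoate; 10 non-1-yne
Product: 13 benzyl 2,4-bis(benzyloxy)-6-[(E)-2-methoxy-4-oxotridec-2-en-5-ynyl]benzoate, via lithium non-1-ynide 11 (not isolated), via lithium hemiaminal adduct 12 (not isolated)
Conditions: 10, n-BuLi, THF, −78 °C; then 9, −78 → −20 °C; AcOH, −78 °C
Reagents that add atoms: none
Why: Weinreb ketone synthesis: the acetylide adds once because chelate 12 survives until the quench, and the 2,6-disubstituted benzyl ester is too hindered to compete; the cold acidic quench protonates the released amine before it can add to the ynone.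

Step 6
Reactants: 14 methyl acetoacetate
Product: 15 methyl (E)-3-(trimethylsilyloxy)but-2-enoate
Conditions: TMSCl, Et3N, hexane, 25 °C
Reagents that add atoms: chlorotrimethylsilane, C[Si](C)(C)Cl
Why: O-Silylation of the β-keto ester enol under amine base, the standard first stage of bis-silyl dienol ether preparation.

Step 7
Reactants: 15 methyl (E)-3-(trimethylsilyloxy)but-2-enoate
Product: 17 (1Z)-1-methoxy-1,3-bis(trimethylsilyloxy)buta-1,3-diene, via lithium dienolate 16 (not isolated)
Conditions: LiN(i-Pr)2 (LDA), THF, −78 °C; TMSCl, −78 → 0 °C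
Reagents that add atoms: chlorotrimethylsilane, C[Si](C)(C)Cl
Why: γ-Deprotonation of the silyl enol ether to the ester dienolate and O-silylation, the standard preparation of this acetoacetate dianion equivalent; the diene is used without chromatography.

Step 8
Reactants: 13 benzyl 2,4-bis(benzyloxy)-6-[(E)-2-methoxy-4-oxotridec-2-en-5-ynyl]benzoate; 17 (1Z)-1-methoxy-1,3-bis(trimethylsilyloxy)buta-1,3-diene
Product: 20 benzyl 2,4-bis(benzyloxy)-6-[(E)-4-(2-heptyl-4,6-dihydroxyphenyl)-2-methoxy-4-oxobut-2-enyl]benzoate, via cyclohexadiene cycloadduct 18 (not isolated), via bis(trimethylsilyl) ether 19 (not isolated)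
Conditions: 17 (3 equiv), toluene, 25 → 80 °C; then THF, aq. citric acid, 0 °C
Reagents that add atoms: none
Why: Diels–Alder benzannulation: the electron-rich diene 17 adds across the ynone triple bond of 13 in a normal-demand, strongly asynchronous [4+2] process (at its stepwise limit a Mukaiyama–Michael addition followed by closure of the allenyl enolate onto the silyloxycarbenium carbon) to give cyclohexa-1,4-diene 18. The closest known reaction type is the cycloaddition of 1,3-bis(silyloxy)dienes and mixed methyl silyl ketene acetal dienes with alkynones, alkynoates and haloquinones, which gives resorcinols after loss of alcohol. Ring A closes as a six-membered carbocycle by intermolecular [4+2] cycloaddition, forming C5–C6 and C4a–C8a in one operation. The selectivity needed is regiochemical: the unsubstituted CH2 terminus of 17 has the largest HOMO coefficient and bonds to the heptyl-bearing β carbon of the ynone, so the acetal carbon ends up next to the acyl group. The alkyne reacts in preference to the enone alkene because the methoxy donor makes that trisubstituted alkene electron-rich and inert. Adduct 18 aromatises by 1,4-elimination of methanol from the mixed ketal, the silyloxy group staying on carbon, to give 19, and the buffered acidic work-up hydrolyses the two aryl silyl ethers to 20. The only stereocentre formed, the ketal carbon of 18, is racemic and is erased on aromatisation, so no stereocontrol is required. The hydrogen-bonded ortho-hydroxy ketone of 20 should not cyclise under the cold citric acid work-up, and any chromone 22 formed early is simply carried forward.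

Step 9
Reactants: 20 benzyl 2,4-bis(benzyloxy)-6-[(E)-4-(2-heptyl-4,6-dihydroxyphenyl)-2-methoxy-4-oxobut-2-enyl]benzoate
Product: 22 benzyl 2,4-bis(benzyloxy)-6-[(5-heptyl-7-hydroxy-4-oxo-4H-chromen-2-yl)methyl]benzoate, via 2-methoxychromanone adduct 21 (not isolated)
Conditions: TsOH·H2O (cat.), CH2Cl2, 25 °C
Reagents that add atoms: none
Why: Acid-catalysed 6-endo-trig oxa-Michael addition of the C8a phenol to the β-methoxy enone and elimination of methanol, the standard closure of 2-hydroxyaryl β-alkoxy or β-amino enones to chromones; the C7 hydroxyl cannot reach C2, and the enol ether geometry is irrelevant to an addition–elimination.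

Step 10
Reactants: 22 benzyl 2,4-bis(benzyloxy)-6-[(5-heptyl-7-hydroxy-4-oxo-4H-chromen-2-yl)methyl]benzoate
Product: 23 siphulin (2-[(5-heptyl-7-hydroxy-4-oxo-4H-chromen-2-yl)methyl]-4,6-dihydroxybenzoic acid)
Conditions: H2 (1 atm), 10% Pd/C, EtOAc–MeOH, 25 °C
Reagents that add atoms: none
Why: Catalytic hydrogenolysis of the two benzyl ethers and the benzyl ester in one neutral operation; the trisubstituted, vinylogous-ester C2=C3 bond of the chromone is reduced far more slowly at atmospheric pressure, and the acid-sensitive product is isolated by filtration and evaporation without heating.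

## Compound list

1 | orsellinic acid (2,4-dihydroxy-6-methylbenzoic acid) | Cc1cc(O)cc(O)c1C(=O)O | starting material
2 | benzyl 2,4-bis(benzyloxy)-6-methylbenzoate | Cc1cc(OCc2ccccc2)cc(OCc2ccccc2)c1C(=O)OCc1ccccc1 | intermediate
3 | benzyl 2,4-bis(benzyloxy)-6-(lithiomethyl)benzoate | [Li]Cc1cc(OCc2ccccc2)cc(OCc2ccccc2)c1C(=O)OCc1ccccc1 | intermediate (not isolated)
4 | 2-[3,5-bis(benzyloxy)-2-(benzyloxycarbonyl)phenyl]acetic acid | OC(=O)Cc1cc(OCc2ccccc2)cc(OCc2ccccc2)c1C(=O)OCc1ccccc1 | intermediate
5 | benzyl 2,4-bis(benzyloxy)-6-[2-(2,2-dimethyl-4,6-dioxo-1,3-dioxan-5-yl)-2-oxoethyl]benzoate | CC1(C)OC(=O)C(C(=O)Cc2cc(OCc3ccccc3)cc(OCc3ccccc3)c2C(=O)OCc2ccccc2)C(=O)O1 | intermediate (not isolated)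
6 | benzyl 2,4-bis(benzyloxy)-6-(2,4-dioxobut-3-enyl)benzoate (acylketene) | O=C=CC(=O)Cc1cc(OCc2ccccc2)cc(OCc2ccccc2)c1C(=O)OCc1ccccc1 | intermediate (not isolated)
7 | benzyl 2,4-bis(benzyloxy)-6-{4-[methoxy(methyl)amino]-2,4-dioxobutyl}benzoate | CON(C)C(=O)CC(=O)Cc1cc(OCc2ccccc2)cc(OCc2ccccc2)c1C(=O)OCc1ccccc1 | intermediate
8 | benzyl 2,4-bis(benzyloxy)-6-{2,2-dimethoxy-4-[methoxy(methyl)amino]-4-oxobutyl}benzoate | CON(C)C(=O)CC(OC)(OC)Cc1cc(OCc2ccccc2)cc(OCc2ccccc2)c1C(=O)OCc1ccccc1 | intermediate (not isolated)
9 | benzyl 2,4-bis(benzyloxy)-6-{(E)-2-methoxy-4-[methoxy(methyl)amino]-4-oxobut-2-enyl}benzoate | CON(C)C(=O)/C=C(/OC)Cc1cc(OCc2ccccc2)cc(OCc2ccccc2)c1C(=O)OCc1ccccc1 | intermediate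
10 | non-1-yne | CCCCCCCC#C | starting material
11 | lithium non-1-ynide | CCCCCCCC#C[Li] | intermediate (not isolated)
12 | benzyl 2,4-bis(benzyloxy)-6-{(E)-4-(lithiooxy)-2-methoxy-4-[methoxy(methyl)amino]tridec-2-en-5-ynyl}benzoate (racemic) | CCCCCCCC#CC(O[Li])(/C=C(/OC)Cc1cc(OCc2ccccc2)cc(OCc2ccccc2)c1C(=O)OCc1ccccc1)N(C)OC | intermediate (not isolated)
13 | benzyl 2,4-bis(benzyloxy)-6-[(E)-2-methoxy-4-oxotridec-2-en-5-ynyl]benzoate | CCCCCCCC#CC(=O)/C=C(/OC)Cc1cc(OCc2ccccc2)cc(OCc2ccccc2)c1C(=O)OCc1ccccc1 | intermediate
14 | methyl acetoacetate | COC(=O)CC(C)=O | starting material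
15 | methyl (E)-3-(trimethylsilyloxy)but-2-enoate | COC(=O)/C=C(/O[Si](C)(C)C)C | intermediate
16 | lithium (E)-1-methoxy-3-(trimethylsilyloxy)buta-1,3-dien-1-olate | CO/C(O[Li])=C/C(=C)O[Si](C)(C)C | intermediate (not isolated)
17 | (1Z)-1-methoxy-1,3-bis(trimethylsilyloxy)buta-1,3-diene | CO/C(O[Si](C)(C)C)=C/C(=C)O[Si](C)(C)C | intermediate
18 | benzyl 2,4-bis(benzyloxy)-6-{(E)-4-[2-heptyl-6-methoxy-4,6-bis(trimethylsilyloxy)cyclohexa-1,4-dien-1-yl]-2-methoxy-4-oxobut-2-enyl}benzoate (racemic) | CCCCCCCC1=C(C(=O)/C=C(/OC)Cc2cc(OCc3ccccc3)cc(OCc3ccccc3)c2C(=O)OCc2ccccc2)C(OC)(O[Si](C)(C)C)C=C(O[Si](C)(C)C)C1 | intermediate (not isolated)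
19 | benzyl 2,4-bis(benzyloxy)-6-{(E)-4-[2-heptyl-4,6-bis(trimethylsilyloxy)phenyl]-2-methoxy-4-oxobut-2-enyl}benzoate | CCCCCCCc1cc(O[Si](C)(C)C)cc(O[Si](C)(C)C)c1C(=O)/C=C(/OC)Cc1cc(OCc2ccccc2)cc(OCc2ccccc2)c1C(=O)OCc1ccccc1 | intermediate (not isolated)
20 | benzyl 2,4-bis(benzyloxy)-6-[(E)-4-(2-heptyl-4,6-dihydroxyphenyl)-2-methoxy-4-oxobut-2-enyl]benzoate | CCCCCCCc1cc(O)cc(O)c1C(=O)/C=C(/OC)Cc1cc(OCc2ccccc2)cc(OCc2ccccc2)c1C(=O)OCc1ccccc1 | intermediate
21 | benzyl 2,4-bis(benzyloxy)-6-[(5-heptyl-7-hydroxy-2-methoxy-4-oxochroman-2-yl)methyl]benzoate (racemic) | CCCCCCCc1cc(O)cc2OC(OC)(Cc3cc(OCc4ccccc4)cc(OCc4ccccc4)c3C(=O)OCc3ccccc3)CC(=O)c12 | intermediate (not isolated)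
22 | benzyl 2,4-bis(benzyloxy)-6-[(5-heptyl-7-hydroxy-4-oxo-4H-chromen-2-yl)methyl]benzoate | CCCCCCCc1cc(O)cc2oc(Cc3cc(OCc4ccccc4)cc(OCc4ccccc4)c3C(=O)OCc3ccccc3)cc(=O)c12 | intermediate
23 | siphulin (2-[(5-heptyl-7-hydroxy-4-oxo-4H-chromen-2-yl)methyl]-4,6-dihydroxybenzoic acid) | CCCCCCCc1cc(O)cc2oc(Cc3cc(O)cc(O)c3C(=O)O)cc(=O)c12 | target

## Step count and risk

Total step count: 10. Longest linear sequence: 8 steps (steps 1–5 and 8–10, from 1); the diene branch is steps 6–7.

**Step 8 (key step).**
- What may go wrong: the cycloaddition may be slow, because the ynone carbonyl of 13 is the acceptor end of a vinylogous ester and so less electron-poor than a simple alkynyl ketone. Thermal decay of the labile ketene acetal 17 (silyl migration, adventitious hydrolysis) could then outrun addition. A second risk is diversion to a stepwise Michael–aldol course, in which the central diene carbon attacks the ketone and buries C4 in the new ring.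
- Fallback: set out from 13 and use a thermally robust cyclic diene whose adduct aromatises by retro-Diels–Alder extrusion instead of elimination. Dimedone is O-silylated (TMSCl, Et3N) to 5,5-dimethyl-3-(trimethylsilyloxy)cyclohex-2-en-1-one F1, which is enolised and silylated (LiN(i-Pr)2, TMSCl) to 5,5-dimethyl-1,3-bis(trimethylsilyloxy)cyclohexa-1,3-diene F2. Heating 13 with F2 in toluene at 140 °C in a sealed vessel should form the same two bonds and give the bicyclo[2.2.2]octadiene adduct F3. F3 expels 2-methylpropene and delivers bis-silyl ether 19, where the route is rejoined; the same work-up then gives 20.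

**Step 5.**
- What may go wrong: the acetylide may act as a base on the doubly activated methylene of 9, and the resulting dienolate may close onto the ortho benzyl ester in a Dieckmann-type annulation to a naphthol. The deactivated vinylogous amide carbonyl may also react sluggishly, and the released N,O-dimethylhydroxylamine may add to the ynone if the quench is not cold and acidic.
- Fallback: set out from 9 and change from acyl substitution to aldehyde alkynylation and oxidation. Reduction of 9 with Cp2Zr(H)Cl in THF, which spares esters, gives benzyl 2,4-bis(benzyloxy)-6-[(E)-2-methoxy-4-oxobut-2-enyl]benzoate F4. Weakly basic zinc-mediated addition of 10 (Zn(OTf)2, Et3N, toluene) gives the racemic propargylic alcohol benzyl 2,4-bis(benzyloxy)-6-[(E)-4-hydroxy-2-methoxytridec-2-en-5-ynyl]benzoate F5. Oxidation with MnO2 in CH2Cl2 returns to the route at 13.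

**Step 3.**
- What may go wrong: N,O-dimethylhydroxylamine is a weak nucleophile and is present largely as its salt, so trapping of acylketene 6 may be slower than ketene self-condensation. At 80 °C product 7 may also lactonise through its enol onto the benzyl ester, giving an isocoumarin.
- Fallback: set out from 5 and trap the ketene with solvent methanol, forming the amide later at room temperature. Heating 5 in methanol at 65 °C gives benzyl 2,4-bis(benzyloxy)-6-(4-methoxy-2,4-dioxobutyl)benzoate F6. Trimethyl orthoformate with catalytic H2SO4 in methanol converts F6 through benzyl 2,4-bis(benzyloxy)-6-(2,2,4-trimethoxy-4-oxobutyl)benzoate F7 into benzyl 2,4-bis(benzyloxy)-6-[(E)-2,4-dimethoxy-4-oxobut-2-enyl]benzoate F8. LiOH in aqueous THF cleaves only the unhindered methyl ester to (E)-4-[3,5-bis(benzyloxy)-2-(benzyloxycarbonyl)phenyl]-3-methoxybut-2-enoic acid F9. Coupling of F9 with MeNHOMe·HCl (EDC·HCl, HOBt, i-Pr2NEt, CH2Cl2) returns to the route at 9, bypassing 7 and step 4.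

**Step 10.**
- What may go wrong: over-reduction of the chromone C2=C3 bond to the chromanone if hydrogen uptake is not stopped after the benzyl groups are gone, and decarboxylation of the 2,4-dihydroxybenzoic acid if the product is warmed or exposed to acid during isolation.
- Fallback: set out from 22 and use a non-reductive Lewis-acid dealkylation. BCl3 with pentamethylbenzene as cation scavenger in CH2Cl2 at −78 °C cleaves the aryl benzyl ethers and the benzyl ester without touching the enone, and cold aqueous work-up gives 23 directly.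

## Further compounds

F1 | step 8 | 5,5-dimethyl-3-(trimethylsilyloxy)cyclohex-2-en-1-one | CC1(C)CC(=O)C=C(O[Si](C)(C)C)C1
F2 | step 8 | 5,5-dimethyl-1,3-bis(trimethylsilyloxy)cyclohexa-1,3-diene | CC1(C)CC(O[Si](C)(C)C)=CC(O[Si](C)(C)C)=C1
F3 | step 8 | benzyl 2,4-bis(benzyloxy)-6-{(E)-4-[3-heptyl-8,8-dimethyl-1,5-bis(trimethylsilyloxy)bicyclo[2.2.2]octa-2,5-dien-2-yl]-2-methoxy-4-oxobut-2-enyl}benzoate (racemic) | CCCCCCCC1=C(C(=O)/C=C(/OC)Cc2cc(OCc3ccccc3)cc(OCc3ccccc3)c2C(=O)OCc2ccccc2)C2(O[Si](C)(C)C)C=C(O[Si](C)(C)C)C1C(C)(C)C2
F4 | step 5 | benzyl 2,4-bis(benzyloxy)-6-[(E)-2-methoxy-4-oxobut-2-enyl]benzoate | O=C/C=C(/OC)Cc1cc(OCc2ccccc2)cc(OCc2ccccc2)c1C(=O)OCc1ccccc1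
F5 | step 5 | benzyl 2,4-bis(benzyloxy)-6-[(E)-4-hydroxy-2-methoxytridec-2-en-5-ynyl]benzoate (racemic) | CCCCCCCC#CC(O)/C=C(/OC)Cc1cc(OCc2ccccc2)cc(OCc2ccccc2)c1C(=O)OCc1ccccc1
F6 | step 3 | benzyl 2,4-bis(benzyloxy)-6-(4-methoxy-2,4-dioxobutyl)benzoate | COC(=O)CC(=O)Cc1cc(OCc2ccccc2)cc(OCc2ccccc2)c1C(=O)OCc1ccccc1
F7 | step 3 | benzyl 2,4-bis(benzyloxy)-6-(2,2,4-trimethoxy-4-oxobutyl)benzoate | COC(=O)CC(OC)(OC)Cc1cc(OCc2ccccc2)cc(OCc2ccccc2)c1C(=O)OCc1ccccc1
F8 | step 3 | benzyl 2,4-bis(benzyloxy)-6-[(E)-2,4-dimethoxy-4-oxobut-2-enyl]benzoate | COC(=O)/C=C(/OC)Cc1cc(OCc2ccccc2)cc(OCc2ccccc2)c1C(=O)OCc1ccccc1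
F9 | step 3 | (E)-4-[3,5-bis(benzyloxy)-2-(benzyloxycarbonyl)phenyl]-3-methoxybut-2-enoic acid | OC(=O)/C=C(/OC)Cc1cc(OCc2ccccc2)cc(OCc2ccccc2)c1C(=O)OCc1ccccc1
F0 | step 10 | none | none
A1 | alternative 1 | benzyl 2-(benzyloxy)-6-{[7-(benzyloxy)-5-heptyl-4-oxo-4H-chromen-2-yl]methyl}-4-hydroxybenzoate | CCCCCCCc1cc(OCc3ccccc3)cc2oc(Cc3cc(O)cc(OCc4ccccc4)c3C(=O)OCc3ccccc3)cc(=O)c12
A2 | alternative 1 | benzyl 4-(benzyloxy)-6-{[7-(benzyloxy)-5-heptyl-4-oxo-4H-chromen-2-yl]methyl}-2-oxo-2H-pyran-5-carboxylate | CCCCCCCc1cc(OCc2ccccc2)cc2oc(Cc3oc(=O)cc(OCc4ccccc4)c3C(=O)OCc3ccccc3)cc(=O)c12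
A3 | alternative 1 | 1,1-bis(trimethylsilyloxy)ethene | C=C(O[Si](C)(C)C)O[Si](C)(C)C
A4 | alternative 2 | 5-{[7-(benzyloxy)-5-heptyl-4-oxo-4H-chromen-2-yl]methyl}-2,2-dimethyl-4-oxo-4H-1,3-benzodioxin-7-yl 2,2-dimethylpropanoate | CCCCCCCc1cc(OCc3ccccc3)cc2oc(Cc3cc(OC(=O)C(C)(C)C)cc4OC(C)(C)OC(=O)c34)cc(=O)c12
A5 | alternative 2 | (Z)-3-[3-(benzyloxy)-5-heptylphenoxy]-4-[7-(2,2-dimethylpropanoyloxy)-2,2-dimethyl-4-oxo-4H-1,3-benzodioxin-5-yl]but-2-enoic acid | CCCCCCCc1cc(OCc2ccccc2)cc(O/C(Cc2cc(OC(=O)C(C)(C)C)cc3OC(C)(C)OC(=O)c23)=C\C(=O)O)c1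
A6 | alternative 3 | benzyl 2,4-bis(benzyloxy)-6-{[7-(benzyloxy)-5-heptyl-4-oxo-4H-chromen-2-yl]methyl}benzoate | CCCCCCCc1cc(OCc3ccccc3)cc2oc(Cc3cc(OCc4ccccc4)cc(OCc4ccccc4)c3C(=O)OCc3ccccc3)cc(=O)c12
A7 | alternative 3 | 4-(benzyloxy)-2-heptyl-6-hydroxybenzaldehyde | CCCCCCCc1cc(OCc2ccccc2)cc(O)c1C=O
A8 | alternative 3 | benzyl 2,4-bis(benzyloxy)-6-{3-[dimethyl(oxo)-λ6-sulfanylidene]-2-oxopropyl}benzoate | CS(C)(=O)=CC(=O)Cc1cc(OCc2ccccc2)cc(OCc2ccccc2)c1C(=O)OCc1ccccc1
A9 | alternative 3 | 5-heptylresorcinol (5-heptylbenzene-1,3-diol) | CCCCCCCc1cc(O)cc(O)c1
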